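## Structural features

The target is a bicyclic diterpenoid acid of the labdane type. It is a trans-fused decalin (ring A: C1–C5 and C10; ring B: C5–C10) with a gem-dimethyl group at C4, an angular methyl (C20) at C10, an exocyclic methylene (C17) at C8, and a saturated chain C11–C16 at C9 that ends in the free C15 acid and carries a methyl stereocentre at C13. The ring stereocentres C5, C10 and C9 are contiguous: H5 and C11 lie on one face, C20 and H9 on the other, so the side chain is axial (a 9-epi-ent-labdane core, 5R,9S,10R). C2 (S) carries the isovalerate on an axial oxygen flanked by two syn-axial methyl groups (C20 and one C4 methyl), and C13 (S) is too remote to be controlled from the ring. The fragile points are the 8(17)-alkene (acid-promoted migration into the ring), the pairing of an isovalerate with a free acid, and, in any intermediate with a C8 carbonyl, the C9 centre, whose axial chain can epimerise to the equatorial position. The real difficulty is the quaternary C10 next to a C9 centre of the less stable configuration, both with absolute control and beside the fully substituted C4. The key step exploits the fact that ring A plus C6, C7, oxygen-bearing C8 and C9 is a ring-oxygenated β-ionone extended at its ketone: C10=C5–C6=C7–C8=C9 is a hexatriene, and closing the single bond C9–C10 gives ring B while translating olefin geometry into the C9/C10 relationship.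

## Logic of the disconnections

**27 ⇒ 26.** Bond concerned: O–CH3 of a C15 methyl ester. The acid must stay masked through acetylide, hydride and acylation chemistry. The gain is compatibility, not skeleton. The forward hydrolysis must spare the C2 isovalerate, which its axial, doubly flanked position should allow.

**26 ⇒ 24 + 25.** Cut: the acyl C–O bond at C2. This removes five carbons and leaves the hindered axial alcohol to be acylated last but one, under forcing conditions.

**24 ⇒ 23 ⇒ 22.** The axial C2–O bond is traced through the C2 ketone to the equatorial epimer (the C2–H bond is made last). An axial oxygen syn to two methyl groups cannot be used to steer ring construction, whereas an equatorial one can. The demand is that hydride attacks 23 only from the equatorial side.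

**22 ⇒ 21 ⇒ 20.** Cuts: O–Si, then C8=C17. C17 is the only carbon absent from the ionone-type precursor, and removing it leaves a C8 carbonyl, the natural product of an enol ether. The methylenation must not enolise towards C9.

**20 ⇒ 19 ⇒ 18.** Cuts: the C5–H and C6–H bonds (hydrogenation of C5=C6), then the enol O–Si bond. This returns ring B to the cyclohexadiene oxidation level. The demands are hydrogen at C5 trans to C20 and protonation of the dienolate at C7.

**18 ⇒ 17.** Cut: C9–C10, the only ring B bond missing from the chain. Ring B, the quaternary centre and C9 are removed in one stroke. The forward step must close a fully substituted terminus with an inside methyl and must choose one face of ring A.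

**17 ⇒ 16 ⇒ 15.** The two hydrogens at C6 and C7 are removed (alkyne), then the enol O–Si bond with the C9–H bond. In this order a Z alkene never stands next to a free C8 carbonyl, so closure through oxygen is excluded. The demands are a clean syn semi-hydrogenation and a Z enol ether.

**15 ⇒ 8 + 13.** Cut: C7–C8 (alkynyl–acyl). This is the convergent bond between ring A and the chain. The acetylide must attack the Weinreb amide and not the ester.

**8 ⇒ 5 + 6; 5 ⇒ 3 ⇒ 2 ⇒ 1.** Cuts: C5–C6 (sp2–sp), then the C5–O triflate bond together with a C1–H bond, then O–Si, then the carbinol C–H. The single ring stereocentre is reduced to an enantioselective carbonyl reduction of 1.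

**13 ⇒ 10 + 11; 10 ⇒ 9.** Cut: C11–C12, with a carboxyl restored on C12, then the ester C–O bond of the half-ester. C13 becomes the prochiral centre of a meso anhydride. The demands are an efficient primary-radical addition and an enantioselective ring opening.

## Other disconnections considered

**Alternative 1:** The cuts are C1–C2 and C9–C10, which open both rings and lead to the acyclic aldehyde A1, whose only ring-relevant stereocentre is C5.
- **Forward step.** SnCl4 activates the C2 aldehyde, the isopropenyl group attacks it through C1 (Prins step), and the tertiary C10 cation is trapped by the allylsilane through C9. Loss of silicon leaves the 8(17)-alkene, so A2 would form with both rings, C2, C10 and C9 in one operation.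
- **In its favour.** The exocyclic methylene arrives in the key step, so no 8-ketone and no epimerisable C9 centre are ever handled. C5 is fixed from the start and is not the outcome of a late hydrogenation. On these two points it is the better plan.
- **Against it here.** The axial C11 chain requires the allylsilane isomer with C11 cis to C7. This is Z along the chain but E by the sequence rule, because CH2SiMe3 outranks C7. In the chair transition state that substituent is forced axial against the forming quaternary centre, so boat pathways and the C9 epimer lie close in energy. The aldehyde-initiated step competes with a simple carbonyl-ene reaction and with chloride capture of the cation. A1 itself, with a stereocentre flanked by three different chains and a geometrically pure trisubstituted allylsilane, is a long synthesis.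
- **Comparison.** At C2 the two plans are equal: both deliver the equatorial oxygen and need the same oxidation–reduction inversion. The alternative must also raise C15 from silyl ether to acid. The chosen plan sets C9 against C10 by orbital symmetry, the alternative only by a conformational preference of a cation. The alternative is shorter after its key step and longer before it.

**Alternative 2:** The cuts are C1–C10 and C4–C5, which take ring A apart into the 2-silyloxydiene A3 and the enedione A4.
- **Forward step.** A chiral Lewis acid (an oxazaborolidinium salt is the obvious choice) would catalyse the Diels–Alder reaction to the cis-fused dione A5, with the C10 quaternary centre set by the catalyst.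
- **In its favour.** Absolute configuration at C10 comes from a catalyst acting at the reacting centre, which is better than the three-bond relay from C2 in the chosen plan. C2 arrives at the ketone level, so the axial alcohol needs one reduction and no inversion, again better. The bicycle is reached in one step from two small achiral compounds.
- **Against it here.** A3 carries two methyl groups on its reacting terminus, which disfavours the s-cis conformer. The new C4–C5 bond joins a fully substituted carbon to a tertiary one next to the forming quaternary centre, at the limit of what catalysed cycloadditions tolerate. A5 is far from the target: the C6 carbonyl must be removed, C5 epimerised to the trans fusion, the whole C11–C16 chain added at C9 with an axial outcome, and C8 functionalised and methylenated.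
- **Comparison.** The alternative solves C10 and C2 well and leaves C9, the hardest centre, open; the chosen plan solves C9 and C10 together and pays at C2. Both key steps are concerted, but only the electrocyclisation transfers stereochemical information to C9. The alternative is equal or better up to the bicycle and clearly worse after it.

**Alternative 3:** The cuts are C6–C7 and, as in the chosen plan, C9–C10; they lead to the ring A enal A6 and methyl acetoacetate A7.
- **Forward step.** Condensation at C6–C7, then enolisation or enamine formation towards the acetyl methyl group, would give a push–pull triene that electrocyclises in the same flask to the enol A8.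
- **In its favour.** The acceptor at C7 and the donor at C8 should lower the barrier of the same ring closure markedly. No Z alkene has to be made, because one of the two acyl groups at C7 is always cis to ring A. The bicycle is reached in one step from the enal. In rate and in step economy up to the bicycle it is the better plan; in face selectivity at C10 it is the equal, since the same C2 silyloxy group is the only control element.
- **Against it here.** The C9 terminus is a CH2 group, so the electrocyclisation no longer sets C9, and orbital symmetry is not used for the one centre that is hard to obtain otherwise. The C11–C16 chain with its C13 centre must be attached later by alkylation at C9. The C7 ester must be removed by decarboxylation under conditions that endanger the epimerisable C9. The free carbonyl of the condensation product can close onto C10 through oxygen instead of carbon.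
- **Comparison.** The chosen plan carries the complete chain through the ring closure and the alternative does not. The two are the same pericyclic event with different substituents. The alternative wins before the bicycle and loses after it.

Key step: step 10

Assumption: labdane numbering (C1–C20) is used for ring-containing compounds; in steps 1 and 5 the catalyst enantiomer named is the one expected from the usual models, and the antipodal catalyst (equally available) is taken if the sign of rotation of 2 or 10 shows the opposite sense.

## Route

Step 1
Reactants: 1 ketoisophorone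
Product: 2 (4R)-4-hydroxy-2,6,6-trimethylcyclohex-2-en-1-one
Conditions: RuCl(p-cymene)[(R,R)-TsDPEN] (1 mol%), i-PrOH, rt
Reagents that add atoms: none
Why: Noyori–Ikariya asymmetric transfer hydrogenation of the less hindered enone-type C4 carbonyl; the C1 carbonyl next to the quaternary carbon is not touched. The alkene takes the role of the aryl group in the usual model, so the (R,R) catalyst should give the R carbinol, which becomes C2 of the decalin.

Step 2
Reactants: 2 (4R)-4-hydroxy-2,6,6-trimethylcyclohex-2-en-1-one
Product: 3 (4R)-4-(tert-butyldimethylsilyloxy)-2,6,6-trimethylcyclohex-2-en-1-one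
Conditions: TBSCl, imidazole, DMF, rt
Reagents that add atoms: tert-butyldimethylsilyl chloride, CC(C)(C)[Si](C)(C)Cl
Why: Standard silylation of a secondary allylic alcohol; the silyl ether withstands every step up to step 14 and is the equatorial control element of the key step.

Step 3
Reactants: 3 (4R)-4-(tert-butyldimethylsilyloxy)-2,6,6-trimethylcyclohex-2-en-1-one
Product: 5 (4S)-4-(tert-butyldimethylsilyloxy)-2,6,6-trimethylcyclohex-1-en-1-yl trifluoromethanesulfonate, via lithium enolate 4 (not isolated)
Conditions: Li[HB(s-Bu)3] (L-Selectride), THF, −78 °C; then PhNTf2, −78 °C to rt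
Reagents that add atoms: N-phenylbis(trifluoromethanesulfonimide), O=S(=O)(N(c1ccccc1)S(=O)(=O)C(F)(F)F)C(F)(F)F
Why: Conjugate hydride addition to the β-unsubstituted enone (1,2-attack is blocked by the quaternary carbon and the α-methyl group) gives the tetrasubstituted enolate regiospecifically, and O-triflation traps it. No stereocentre is formed; the descriptor changes from R to S only because the ranking of the ring branches changes.

Step 4
Reactants: 5 (4S)-4-(tert-butyldimethylsilyloxy)-2,6,6-trimethylcyclohex-1-en-1-yl trifluoromethanesulfonate; 6 ethynyltrimethylsilane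
Product: 8 tert-butyl{[(1S)-4-ethynyl-3,5,5-trimethylcyclohex-3-en-1-yl]oxy}dimethylsilane, via alkynylsilane 7 (not isolated)
Conditions: Pd(PPh3)4 (5 mol%), CuI, Et3N, DMF, 60 °C; then K2CO3, MeOH, rt
Reagents that add atoms: none
Why: Sonogashira coupling of the hindered alkenyl triflate, a standard partner of this trimethylcyclohexenyl type, followed by protodesilylation of the alkynylsilane with methanolic carbonate in the same flask. The alkyl silyl ether is stable to both stages.

Step 5
Reactants: 9 3-methylglutaric anhydride
Product: 10 (3S)-5-methoxy-3-methyl-5-oxopentanoic acid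
Conditions: (DHQD)2AQN (10 mol%), MeOH (10 equiv), Et2O, −40 °C
Reagents that add atoms: methanol, CO
Why: Cinchona-alkaloid-catalysed enantioselective methanolysis (desymmetrisation) of the meso anhydride; the catalyst acts as a chiral general base and distinguishes the enantiotopic carbonyl groups. This sets C13 (S).

Step 6
Reactants: 10 (3S)-5-methoxy-3-methyl-5-oxopentanoic acid; 11 N-methoxy-N-methylacrylamide
Product: 13 methyl (3S)-7-[methoxy(methyl)amino]-3-methyl-7-oxoheptanoate, via N-hydroxyphthalimide ester 12 (not isolated)
Conditions: N-hydroxyphthalimide, DIC, DMAP (cat.), CH2Cl2, rt; then Ni(ClO4)2·6H2O (20 mol%), Zn, LiCl, MeCN, rt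
Reagents that add atoms: none
Why: Decarboxylative Giese addition of a redox-active ester: single-electron reduction releases CO2 and phthalimide, and the primary C12 radical adds to the terminal carbon of the acrylamide. The C13 centre is β to the radical and is not affected.

Step 7
Reactants: 8 tert-butyl{[(1S)-4-ethynyl-3,5,5-trimethylcyclohex-3-en-1-yl]oxy}dimethylsilane; 13 methyl (3S)-7-[methoxy(methyl)amino]-3-methyl-7-oxoheptanoate
Product: 15 methyl (3S)-9-[(4S)-4-(tert-butyldimethylsilyloxy)-2,6,6-trimethylcyclohex-1-en-1-yl]-3-methyl-7-oxonon-8-ynoate, via magnesium acetylide 14 (not isolated)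
Conditions: i-PrMgCl, THF, 0 °C to rt; then 13, 0 °C to rt; aq. NH4Cl
Reagents that add atoms: none
Why: Weinreb ketone synthesis with an alkynyl Grignard reagent; the chelated tetrahedral adduct stops at the ketone stage. A magnesium acetylide at 0 °C should not attack the methyl ester.

Step 8
Reactants: 15 methyl (3S)-9-[(4S)-4-(tert-butyldimethylsilyloxy)-2,6,6-trimethylcyclohex-1-en-1-yl]-3-methyl-7-oxonon-8-ynoate
Product: 16 methyl (3S,6Z)-7-(tert-butyldimethylsilyloxy)-9-[(4S)-4-(tert-butyldimethylsilyloxy)-2,6,6-trimethylcyclohex-1-en-1-yl]-3-methylnon-6-en-8-ynoate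
Conditions: TBSOTf, Et3N, CH2Cl2, −78 to 0 °C
Reagents that add atoms: tert-butyldimethylsilyl trifluoromethanesulfonate, CC(C)(C)[Si](C)(C)OS(=O)(=O)C(F)(F)F
Why: Soft enolisation; the only α-hydrogens are at C9 and the β-carbon of the ynone is shielded by ring A against amine addition. Deprotonation of the O-silylated oxocarbenium ion in its least strained conformation should place C11 syn to oxygen (Z enol ether, C11 trans to C7).

Step 9
Reactants: 16 methyl (3S,6Z)-7-(tert-butyldimethylsilyloxy)-9-[(4S)-4-(tert-butyldimethylsilyloxy)-2,6,6-trimethylcyclohex-1-en-1-yl]-3-methylnon-6-en-8-ynoate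
Product: 17 methyl (3S,6Z,8Z)-7-(tert-butyldimethylsilyloxy)-9-[(4S)-4-(tert-butyldimethylsilyloxy)-2,6,6-trimethylcyclohex-1-en-1-yl]-3-methylnona-6,8-dienoate
Conditions: H2 (1 atm), Pd/CaCO3 poisoned with Pb(OAc)2 (Lindlar catalyst), quinoline, hexane/EtOAc, 0 °C; crude product kept cold and used at once
Reagents that add atoms: none
Why: Lindlar semi-hydrogenation delivers both hydrogens syn and gives the Z C6=C7 alkene without touching the enol ether geometry. Because the carbonyl is already masked, no Z-dienone and no pyran valence isomer can form.

Step 10
Reactants: 17 methyl (3S,6Z,8Z)-7-(tert-butyldimethylsilyloxy)-9-[(4S)-4-(tert-butyldimethylsilyloxy)-2,6,6-trimethylcyclohex-1-en-1-yl]-3-methylnona-6,8-dienoate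
Product: 18 methyl 2,8-bis(tert-butyldimethylsilyloxy)-17-norlabda-5,7-dien-15-oate (2-silyloxy group trans to the C10 methyl; C11 trans and H9 cis to the C10 methyl; C9, C10 and C13 as in 27)
Conditions: degassed toluene (0.01 M), BHT (cat.), Et3N (trace), sealed vessel, 150 °C
Reagents that add atoms: none
Why: Thermal disrotatory six-electron electrocyclisation of the C10=C5–C6=C7–C8=C9 triene in its helical s-cis,s-cis conformation forms the C9–C10 σ-bond and closes ring B as a 1-silyloxycyclohexa-1,3-diene; the closest known reactions are the thermal closure of previtamin D to pyro- and isopyrocalciferol, which has the same ring-bound fully substituted terminus with an inside methyl, and the thermal closure of 2-silyloxyhexatrienes. Ring B closes in the disrotatory mode that orbital symmetry imposes on a thermal six-electron process. C9 against C10 is fixed by that mode and the olefin geometry: C11 is outside and C20 inside, so they end trans and H9 ends cis to the C10 methyl. The absolute sense at C10, and with it C9, is relayed from C2: ring B forces C20 into the axial position on ring A, and only closure on the face that keeps the C2 silyloxy group equatorial, trans to C20, avoids two syn-axial contacts (with C20 and with one C4 methyl). The step needs periselectivity over the reversible antarafacial [1,7]-hydrogen shift from C20 to C9, which should act only as a resting equilibrium that drains through the irreversible closure at this temperature, and it needs face selectivity, which the conformational argument above should secure. Silylation on oxygen excludes closure through oxygen, and an isomer with C11 inside would close far more slowly and should not be carried into the product.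

Step 11
Reactants: 18 methyl 2,8-bis(tert-butyldimethylsilyloxy)-17-norlabda-5,7-dien-15-oate
Product: 19 methyl 2-(tert-butyldimethylsilyloxy)-8-oxo-17-norlabd-5-en-15-oate (stereocentres as in 18)
Conditions: n-Bu4NF (TBAF), AcOH, THF, −78 to −40 °C
Reagents that add atoms: none
Why: Fluoride cleaves the enol silyl ether selectively (the secondary alkyl silyl ether is inert at this temperature), and acetic acid protonates the dienolate kinetically at the α-carbon C7 to give the deconjugated 5-en-8-one. C9 is not part of the dienolate and keeps its configuration.

Step 12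
Reactants: 19 methyl 2-(tert-butyldimethylsilyloxy)-8-oxo-17-norlabd-5-en-15-oate
Product: 20 methyl 2-(tert-butyldimethylsilyloxy)-8-oxo-17-norlabdan-15-oate (trans-fused; H5 trans to the C10 methyl, cis to C11)
Conditions: Mn(dpm)3 (10 mol%), PhSiH3, t-BuOOH, i-PrOH, rt
Reagents that add atoms: none
Why: Metal-hydride hydrogen-atom-transfer hydrogenation of Mukaiyama type: a hydrogen atom adds to C6, and the tertiary C5 radical should take up hydrogen axially, on the face opposite C20 and the axial C4 methyl, to give the trans-fused decalin. The neutral conditions leave the enolisable C9 centre alone.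

Step 13
Reactants: 20 methyl 2-(tert-butyldimethylsilyloxy)-8-oxo-17-norlabdan-15-oate
Product: 21 methyl 2-(tert-butyldimethylsilyloxy)labd-8(17)-en-15-oate (silyloxy group equatorial; other centres as in 27)
Conditions: Zn, CH2Br2, TiCl4, THF/CH2Cl2, 0 °C to rt
Reagents that add atoms: dibromomethane, BrCBr
Why: Takai–Lombardo methylenation with a non-basic gem-dimetallic reagent, which converts hindered, enolisable ketones without epimerising the α-centre C9; a phosphorus ylide would risk that. Ester and silyl ether are tolerated.

Step 14
Reactants: 21 methyl 2-(tert-butyldimethylsilyloxy)labd-8(17)-en-15-oate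
Product: 22 methyl (2R)-2-hydroxylabd-8(17)-en-15-oate (equatorial alcohol; other centres as in 27)
Conditions: n-Bu4NF (TBAF), THF, rt
Reagents that add atoms: none
Why: Fluoride-mediated cleavage of an unhindered equatorial secondary silyl ether; alkene and methyl ester are inert at room temperature.

Step 15
Reactants: 22 methyl (2R)-2-hydroxylabd-8(17)-en-15-oate
Product: 23 methyl 2-oxolabd-8(17)-en-15-oate (C5, C9, C10, C13 as in 27)
Conditions: Dess–Martin periodinane, NaHCO3, CH2Cl2, rt
Reagents that add atoms: none
Why: Buffered Dess–Martin oxidation of the secondary alcohol; the 1,1-disubstituted alkene and the ester are untouched, and no stereocentre is α to the new ketone.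

Step 16
Reactants: 23 methyl 2-oxolabd-8(17)-en-15-oate
Product: 24 methyl (2S)-2-hydroxylabd-8(17)-en-15-oate (axial alcohol, cis to the C10 methyl)
Conditions: Li[HB(s-Bu)3] (L-Selectride), THF, −78 °C; aq. NH4Cl
Reagents that add atoms: none
Why: Bulky-hydride reduction of a cyclohexanone whose axial trajectory is blocked by two syn-axial methyl groups (C20 and the axial C4 methyl), so hydride enters equatorially and the axial 2S alcohol of the target results. The methyl ester is not reduced at −78 °C.

Step 17
Reactants: 24 methyl (2S)-2-hydroxylabd-8(17)-en-15-oate; 25 isovaleric anhydride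
Product: 26 methyl (2S)-2-(3-methylbutanoyloxy)labd-8(17)-en-15-oate
Conditions: DMAP (1 equiv), Et3N, CH2Cl2, 40 °C
Reagents that add atoms: none
Why: DMAP-mediated acyl transfer from the anhydride; warming and a full equivalent of DMAP compensate for the two syn-axial methyl groups beside the axial hydroxyl.

Step 18
Reactants: 26 methyl (2S)-2-(3-methylbutanoyloxy)labd-8(17)-en-15-oate
Product: 27 (2S,5R,9S,10R,13S)-2-(3-methylbutanoyloxy)labd-8(17)-en-15-oic acid (CNP0168901.1)
Conditions: LiOH·H2O (2 equiv), THF/MeOH/H2O, 0 °C to rt; then dilute HCl to pH 4 at 0 °C
Reagents that add atoms: water, O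
Why: Saponification of the unhindered primary-alkyl methyl ester should be much faster than that of the isovalerate, which sits on an axial oxygen between two syn-axial methyl groups and is β-branched in its acyl part. Cold, brief acidification leaves the exocyclic alkene in place.

## Compound list

1 | ketoisophorone (2,6,6-trimethylcyclohex-2-ene-1,4-dione) | CC1=CC(=O)CC(C)(C)C1=O | starting material
2 | (4R)-4-hydroxy-2,6,6-trimethylcyclohex-2-en-1-one | CC1=C[C@H](O)CC(C)(C)C1=O | intermediate
3 | (4R)-4-(tert-butyldimethylsilyloxy)-2,6,6-trimethylcyclohex-2-en-1-one | CC1=C[C@H](O[Si](C)(C)C(C)(C)C)CC(C)(C)C1=O | intermediate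
4 | lithium (4S)-4-(tert-butyldimethylsilyloxy)-2,6,6-trimethylcyclohex-1-en-1-olate (not isolated) | [Li]OC1=C(C)C[C@H](O[Si](C)(C)C(C)(C)C)CC1(C)C | intermediate
5 | (4S)-4-(tert-butyldimethylsilyloxy)-2,6,6-trimethylcyclohex-1-en-1-yl trifluoromethanesulfonate | CC1=C(OS(=O)(=O)C(F)(F)F)C(C)(C)C[C@@H](O[Si](C)(C)C(C)(C)C)C1 | intermediate
6 | ethynyltrimethylsilane | C#C[Si](C)(C)C | starting material
7 | {[(4S)-4-(tert-butyldimethylsilyloxy)-2,6,6-trimethylcyclohex-1-en-1-yl]ethynyl}trimethylsilane (not isolated) | CC1=C(C#C[Si](C)(C)C)C(C)(C)C[C@@H](O[Si](C)(C)C(C)(C)C)C1 | intermediate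
8 | tert-butyl{[(1S)-4-ethynyl-3,5,5-trimethylcyclohex-3-en-1-yl]oxy}dimethylsilane | CC1=C(C#C)C(C)(C)C[C@@H](O[Si](C)(C)C(C)(C)C)C1 | intermediate
9 | 3-methylglutaric anhydride | CC1CC(=O)OC(=O)C1 | starting material
10 | (3S)-5-methoxy-3-methyl-5-oxopentanoic acid | COC(=O)C[C@@H](C)CC(=O)O | intermediate
11 | N-methoxy-N-methylacrylamide | C=CC(=O)N(C)OC | starting material
12 | N-hydroxyphthalimide ester of 10 (same spatial arrangement at C13; not isolated) | COC(=O)C[C@@H](C)CC(=O)ON1C(=O)c2ccccc2C1=O | intermediate
13 | methyl (3S)-7-[methoxy(methyl)amino]-3-methyl-7-oxoheptanoate | CON(C)C(=O)CCC[C@H](C)CC(=O)OC | intermediate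
14 | chloromagnesium acetylide of 8 (not isolated) | CC1=C(C#C[Mg]Cl)C(C)(C)C[C@@H](O[Si](C)(C)C(C)(C)C)C1 | intermediate
15 | methyl (3S)-9-[(4S)-4-(tert-butyldimethylsilyloxy)-2,6,6-trimethylcyclohex-1-en-1-yl]-3-methyl-7-oxonon-8-ynoate | CC1=C(C#CC(=O)CCC[C@H](C)CC(=O)OC)C(C)(C)C[C@@H](O[Si](C)(C)C(C)(C)C)C1 | intermediate
16 | methyl (3S,6Z)-7-(tert-butyldimethylsilyloxy)-9-[(4S)-4-(tert-butyldimethylsilyloxy)-2,6,6-trimethylcyclohex-1-en-1-yl]-3-methylnon-6-en-8-ynoate | CC1=C(C#C/C(O[Si](C)(C)C(C)(C)C)=C/CC[C@H](C)CC(=O)OC)C(C)(C)C[C@@H](O[Si](C)(C)C(C)(C)C)C1 | intermediate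
17 | methyl (3S,6Z,8Z)-7-(tert-butyldimethylsilyloxy)-9-[(4S)-4-(tert-butyldimethylsilyloxy)-2,6,6-trimethylcyclohex-1-en-1-yl]-3-methylnona-6,8-dienoate (key-step precursor) | CC1=C(/C=C\C(O[Si](C)(C)C(C)(C)C)=C\CC[C@H](C)CC(=O)OC)C(C)(C)C[C@@H](O[Si](C)(C)C(C)(C)C)C1 | intermediate
18 | methyl 2,8-bis(tert-butyldimethylsilyloxy)-17-norlabda-5,7-dien-15-oate (key-step product; 2-silyloxy trans to C20, C11 trans to C20) | CC(C)(C)[Si](C)(C)OC1=CC=C2C(C)(C)C[C@@H](O[Si](C)(C)C(C)(C)C)C[C@@]2(C)[C@H]1CC[C@H](C)CC(=O)OC | intermediate
19 | methyl 2-(tert-butyldimethylsilyloxy)-8-oxo-17-norlabd-5-en-15-oate | O=C1CC=C2C(C)(C)C[C@@H](O[Si](C)(C)C(C)(C)C)C[C@@]2(C)[C@H]1CC[C@H](C)CC(=O)OC | intermediate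
20 | methyl 2-(tert-butyldimethylsilyloxy)-8-oxo-17-norlabdan-15-oate (trans-fused) | O=C1CC[C@@H]2C(C)(C)C[C@@H](O[Si](C)(C)C(C)(C)C)C[C@@]2(C)[C@H]1CC[C@H](C)CC(=O)OC | intermediate
21 | methyl 2-(tert-butyldimethylsilyloxy)labd-8(17)-en-15-oate (equatorial silyloxy) | C=C1CC[C@@H]2C(C)(C)C[C@@H](O[Si](C)(C)C(C)(C)C)C[C@@]2(C)[C@H]1CC[C@H](C)CC(=O)OC | intermediate
22 | methyl (2R)-2-hydroxylabd-8(17)-en-15-oate (equatorial alcohol) | C=C1CC[C@@H]2C(C)(C)C[C@@H](O)C[C@@]2(C)[C@H]1CC[C@H](C)CC(=O)OC | intermediate
23 | methyl 2-oxolabd-8(17)-en-15-oate | C=C1CC[C@@H]2C(C)(C)CC(=O)C[C@@]2(C)[C@H]1CC[C@H](C)CC(=O)OC | intermediate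
24 | methyl (2S)-2-hydroxylabd-8(17)-en-15-oate (axial alcohol) | C=C1CC[C@@H]2C(C)(C)C[C@H](O)C[C@@]2(C)[C@H]1CC[C@H](C)CC(=O)OC | intermediate
25 | isovaleric anhydride (3-methylbutanoic anhydride) | CC(C)CC(=O)OC(=O)CC(C)C | starting material
26 | methyl (2S)-2-(3-methylbutanoyloxy)labd-8(17)-en-15-oate | C=C1CC[C@@H]2C(C)(C)C[C@H](OC(=O)CC(C)C)C[C@@]2(C)[C@H]1CC[C@H](C)CC(=O)OC | intermediate
27 | (2S,5R,9S,10R,13S)-2-(3-methylbutanoyloxy)labd-8(17)-en-15-oic acid (CNP0168901.1) | C=C1CC[C@@H]2C(C)(C)C[C@H](OC(=O)CC(C)C)C[C@@]2(C)[C@H]1CC[C@H](C)CC(=O)O | target

## Step count and least certain steps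

Total: 18 steps. Longest linear sequence: 16 steps (steps 1–4 and 7–18, from 1). The side-chain branch (steps 5 and 6) has 2 steps.

**Step 10 (key step).**
- Most likely failure: insufficient face selectivity. The only controlling centre, C2, is three bonds from C10 and acts through a conformational preference of ring A, not through direct shielding. The diastereomers differ in the ring relationship of C2 to C9/C10 and should be separable at 18 or 22.
- Second failure: loss of material at 150 °C. The closure onto a fully substituted terminus with an inside methyl is slow, so the [1,7]-shifted isomer may close at its other pair of termini, and [1,5]-hydrogen migration in the product diene or silyl transfer may set in.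
- Fallback (photochemical conrotatory closure at low temperature, where hydrogen shifts are frozen): from 15, kinetic enolisation (LiN(i-Pr)2 with TBSCl present, THF, −78 °C) gives the E enol ether, methyl (3S,6E)-7-(tert-butyldimethylsilyloxy)-9-[(4S)-4-(tert-butyldimethylsilyloxy)-2,6,6-trimethylcyclohex-1-en-1-yl]-3-methylnon-6-en-8-ynoate F1. Lindlar semi-hydrogenation gives the triene with both C11 and C20 inside, methyl (3S,6E,8Z)-7-(tert-butyldimethylsilyloxy)-9-[(4S)-4-(tert-butyldimethylsilyloxy)-2,6,6-trimethylcyclohex-1-en-1-yl]-3-methylnona-6,8-dienoate F2. Irradiation (300–350 nm, pentane, −20 °C) closes it in the conrotatory mode, which places two inside groups trans, and so leads to 18, where the route is rejoined. Competing Z/E isomerisation of the central alkene is this fallback's own weak point.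

**Step 9.**
- Most likely failure: stalling or over-reduction. The alkyne lies between a tetrasubstituted alkene carbon and a fully substituted enol ether carbon, and the triene product competes for the catalyst. Any E enol ether from step 8 is also carried into 17.
- Fallback (order of semi-reduction and enolisation exchanged): from 15, Lindlar semi-hydrogenation of the more reactive ynone gives the Z-dienone, methyl (3S,8Z)-9-[(4S)-4-(tert-butyldimethylsilyloxy)-2,6,6-trimethylcyclohex-1-en-1-yl]-3-methyl-7-oxonon-8-enoate F3, in equilibrium with its 2H-pyran valence isomer F4. Soft enolisation of the mixture (TBSOTf, Et3N, CH2Cl2, −78 °C) drains the open form, and the bulky cis substituent at the carbonyl enforces the Z enol ether. The route is rejoined at 17.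

**Step 12.**
- Most likely failure: hydrogen delivery to the C5 radical from the wrong face, because the axial C11 chain sits syn-axial on the face that must be attacked; partial reduction of the C8 ketone is a second risk.
- Fallback (hydrogenate before unveiling the ketone): from 18, H2 over PtO2 in EtOAc saturates C5=C6, the non-oxygenated double bond of the 5,7-diene, from the face opposite C20, as sterol 5,7-dienes do. This gives methyl 2,8-bis(tert-butyldimethylsilyloxy)-17-norlabd-7-en-15-oate F5 (H5 trans to C20). n-Bu4NF/AcOH then cleaves the enol ether and gives 20, where the route is rejoined; 19 is bypassed.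

**Step 6.**
- Most likely failure: inefficient capture of the primary radical by the acrylamide (simple reduction of the activated ester, or oligomerisation of the acceptor).
- Fallback (polar chain extension without decarboxylation): from 10, BH3·SMe2 reduces the acid to methyl (3S)-5-hydroxy-3-methylpentanoate F6. Dess–Martin oxidation gives methyl (3S)-3-methyl-5-oxopentanoate F7. Wittig reaction with Ph3P=CHC(O)N(OMe)Me gives methyl (3S,5E)-7-[methoxy(methyl)amino]-3-methyl-7-oxohept-5-enoate F8. Hydrogenation (H2, Pd/C) gives 13, where the route is rejoined.

**Step 18.**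
- Most likely failure: partial cleavage of the isovalerate during saponification if the methyl ester reacts more slowly than expected.
- Fallback (order of hydrolysis and acylation exchanged): from 24, LiOH gives (2S)-2-hydroxylabd-8(17)-en-15-oic acid F9. Acylation with excess 25 and DMAP, followed by aqueous hydrolysis of the mixed anhydride at C15, gives 27 directly.

## Further compounds

F1 | step 10 | methyl (3S,6E)-7-(tert-butyldimethylsilyloxy)-9-[(4S)-4-(tert-butyldimethylsilyloxy)-2,6,6-trimethylcyclohex-1-en-1-yl]-3-methylnon-6-en-8-ynoate | CC1=C(C#C/C(O[Si](C)(C)C(C)(C)C)=C\CC[C@H](C)CC(=O)OC)C(C)(C)C[C@@H](O[Si](C)(C)C(C)(C)C)C1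
F2 | step 10 | methyl (3S,6E,8Z)-7-(tert-butyldimethylsilyloxy)-9-[(4S)-4-(tert-butyldimethylsilyloxy)-2,6,6-trimethylcyclohex-1-en-1-yl]-3-methylnona-6,8-dienoate | CC1=C(/C=C\C(O[Si](C)(C)C(C)(C)C)=C/CC[C@H](C)CC(=O)OC)C(C)(C)C[C@@H](O[Si](C)(C)C(C)(C)C)C1
F3 | step 9 | methyl (3S,8Z)-9-[(4S)-4-(tert-butyldimethylsilyloxy)-2,6,6-trimethylcyclohex-1-en-1-yl]-3-methyl-7-oxonon-8-enoate | CC1=C(/C=C\C(=O)CCC[C@H](C)CC(=O)OC)C(C)(C)C[C@@H](O[Si](C)(C)C(C)(C)C)C1
F4 | step 9 | 2H-pyran valence isomer of F3 (O bonded to C8 and C10; both C10 epimers, in equilibrium with F3) | CC12OC(CCC[C@H](C)CC(=O)OC)=CC=C1C(C)(C)C[C@@H](O[Si](C)(C)C(C)(C)C)C2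
F5 | step 12 | methyl 2,8-bis(tert-butyldimethylsilyloxy)-17-norlabd-7-en-15-oate (H5 trans to C20) | CC(C)(C)[Si](C)(C)OC1=CC[C@@H]2C(C)(C)C[C@@H](O[Si](C)(C)C(C)(C)C)C[C@@]2(C)[C@H]1CC[C@H](C)CC(=O)OC
F6 | step 6 | methyl (3S)-5-hydroxy-3-methylpentanoate | COC(=O)C[C@@H](C)CCO
F7 | step 6 | methyl (3S)-3-methyl-5-oxopentanoate | COC(=O)C[C@@H](C)CC=O
F8 | step 6 | methyl (3S,5E)-7-[methoxy(methyl)amino]-3-methyl-7-oxohept-5-enoate | COC(=O)C[C@@H](C)C/C=C/C(=O)N(C)OC
F9 | step 18 | (2S)-2-hydroxylabd-8(17)-en-15-oic acid (other centres as in 27) | C=C1CC[C@@H]2C(C)(C)C[C@H](O)C[C@@]2(C)[C@H]1CC[C@H](C)CC(=O)O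
A1 | alternative 1 | 13-(tert-butyldiphenylsilyloxy)-3,3,11-trimethyl-4-(prop-1-en-2-yl)-7-[(trimethylsilyl)methyl]tridec-7-enal (7E by the sequence rule, chain carbons 6 and 9 cis) | O=CCC(C)(C)[C@H](C(C)=C)CC/C(C[Si](C)(C)C)=C\CC[C@H](C)CCO[Si](c1ccccc1)(c1ccccc1)C(C)(C)C
A2 | alternative 1 | 9-epi-ent-labd-8(17)-ene-2,15-diol 15-tert-butyldiphenylsilyl ether (C2 hydroxyl equatorial) | C=C1CC[C@@H]2C(C)(C)C[C@@H](O)C[C@@]2(C)[C@H]1CC[C@H](C)CCO[Si](c1ccccc1)(c1ccccc1)C(C)(C)C
A3 | alternative 2 | tert-butyldimethyl[(4-methylpenta-1,3-dien-2-yl)oxy]silane | C=C(O[Si](C)(C)C(C)(C)C)C=C(C)C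
A4 | alternative 2 | 2-methylcyclohex-2-ene-1,4-dione | CC1=CC(=O)CCC1=O
A5 | alternative 2 | cis-fused bicyclic 6,9-dione with C2 silyl enol ether | O=C1CCC(=O)[C@H]2C(C)(C)C=C(O[Si](C)(C)C(C)(C)C)C[C@@]12C
A6 | alternative 3 | (4S)-4-(tert-butyldimethylsilyloxy)-2,6,6-trimethylcyclohex-1-ene-1-carbaldehyde | CC1=C(C=O)C(C)(C)C[C@@H](O[Si](C)(C)C(C)(C)C)C1
A7 | alternative 3 | methyl acetoacetate | CC(=O)CC(=O)OC
A8 | alternative 3 | bicyclic 8-hydroxy-5,7-diene-7-carboxylate (enol of the β-keto ester) | COC(=O)C1=C(O)C[C@]2(C)C[C@H](O[Si](C)(C)C(C)(C)C)CC(C)(C)C2=C1
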